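The plan hinges on breaking ring B at C2'–C3' and reading it as an isomer of a 2-pyrone. Ring B has O5' flanked by C6' (CH3) and C4' (OH), with C3' a bare CH until late; a symmetric 3-(benzyloxy)pentane-2,4-dione condensed with a malonate, the source of C1', C2' and the carboxyl carbon, leaves exactly this pattern. In a single operation methoxide unlocks the lactone and the liberated acetyl carbon (C3') acylates the adjacent ester (C2'), delivering a resorcylate whose O5' is already set apart. The precursor is tert-butyl 5-(benzyloxy)-4,6-dimethyl-2-oxo-2H-pyran-3-carboxylate; the tert-butyl ester lasts through depside coupling with ring A and falls to acid at the end.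

Key step: step 4

Remark on locants: ring B is numbered C1' (carboxyl-bearing), C2' (OH), C3' (CHO), C4' (OH), C5' (O-acyl), C6' (CH3), and ring A likewise without primes. In the monocyclic compounds the plain benzoate locants 1–6 correspond to these positions.

Assumption: mono-tert-butyl malonate 5 and methyl orsellinate 12 are taken as commercial. The ring B carboxyl is carried as its tert-butyl ester from the malonate stage onward, so the hindered resorcylate needs no ester exchange and the last step is a mild acidolysis that spares the depside link.

Step 1
Reactants: 1 acetylacetone (pentane-2,4-dione)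
Product: 2 3-diazopentane-2,4-dione
Conditions: 4-AcNHC6H4SO2N3, Et3N, MeCN, 0 °C to rt
Reagents that add atoms: 4-acetamidobenzenesulfonyl azide, CC(=O)Nc1ccc(cc1)S(=O)(=O)N=[N+]=[N-]
Why: Regitz diazo transfer, in which the triethylammonium enolate of the 1,3-diketone attacks the terminal nitrogen of the sulfonyl azide and the adduct collapses to the diazo diketone and the sulfonamide.

Step 2
Reactants: 2 3-diazopentane-2,4-dione; 3 benzyl alcohol
Product: 4 3-(benzyloxy)pentane-2,4-dione
Conditions: Rh2(OAc)4 (1 mol %), toluene, 80 °C, slow addition of 2
Reagents that add atoms: none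
Why: Dirhodium carbenoid O–H insertion, in which Rh2(OAc)4 expels N2 and the electrophilic carbenoid is trapped by benzyl alcohol through an oxonium ylide and proton shift, placing the protected oxygen on the central carbon of a still symmetric diketone.

Step 3
Reactants: 4 3-(benzyloxy)pentane-2,4-dione; 5 mono-tert-butyl malonate
Product: 7 tert-butyl 5-(benzyloxy)-4,6-dimethyl-2-oxo-2H-pyran-3-carboxylate, via enol malonate 6 (not isolated)
Conditions: DCC, DMAP (cat.), CH2Cl2, 0 °C to rt; then DBU (cat.), rt
Reagents that add atoms: none
Why: Carbodiimide (Steglich-type) O-acylation of the diketone enol by the malonic half-ester, then intramolecular Knoevenagel condensation of the malonate CH2 onto the remaining ketone and dehydration to the 2-pyrone; the benzyloxy group on the central carbon disfavours C-acylation, and DMAP-mediated acyl exchange should funnel either enol ester geometry through the cyclisable one.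

Step 4
Reactants: 7 tert-butyl 5-(benzyloxy)-4,6-dimethyl-2-oxo-2H-pyran-3-carboxylate
Product: 9 tert-butyl 5-(benzyloxy)-2,4-dihydroxy-6-methylbenzoate, via open-chain keto malonate 8 (not isolated)
Conditions: NaOCH3 (3 equiv), CH3OH, reflux; then AcOH, 0 °C
Reagents that add atoms: none
Why: Methoxide adds to the lactone carbonyl (pyrone C2) and the ring opens to the enolate of 8, in which the newly made methyl ester stands cis to the acetyl-bearing chain; proton exchange with methanol gives a small share of the terminal acetyl enolate, whose carbon (C3') attacks that methyl ester carbonyl (C2'), methoxide leaves, and two enolisations deliver the aromatic resorcylate as its chelated phenoxide. The closest known reaction type is the alkoxide-induced recyclisation of 6-methyl-2-pyrones to resorcinols, in essence a lactone methanolysis followed by an intramolecular Claisen (Dieckmann-type) condensation. Ring B closes in the 6-(enolendo)-exo-trig mode, because both enolate carbons (C3' and C4') become ring atoms while the ester C=O oxygen stays outside the ring, a geometrically favoured closure. No stereocentre is formed, and the racemic C5' centre of 8 disappears on aromatisation. The step needs chemoselectivity for carbon acylation through the methyl terminus over re-lactonisation and over retro-Claisen loss of the acetyl group: re-lactonisation only returns 7, the acetyl carbonyl is largely masked because 8 rests as its C5'-deprotonated dienolate, and irreversible aromatisation drains both equilibria. The tert-butyl ester should be kept because the unhindered methyl ester is the better acyl acceptor and tert-butyl esters resist methoxide, and the symmetry of the parent diketone leaves no regiochemical choice.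

Step 5
Reactants: 9 tert-butyl 5-(benzyloxy)-2,4-dihydroxy-6-methylbenzoate
Product: 10 tert-butyl 5-(benzyloxy)-3-formyl-2,4-dihydroxy-6-methylbenzoate
Conditions: MgCl2, Et3N, (CH2O)n, MeCN, reflux; then cold dilute HCl
Reagents that add atoms: paraformaldehyde (formaldehyde), C=O
Why: Magnesium-mediated ortho-formylation of a phenol (Casnati–Skattebøl), in which the magnesium phenoxide delivers formaldehyde to C3', the only unsubstituted ring carbon and ortho to both O2' and O4', and a second formaldehyde oxidises the hydroxymethyl intermediate by hydride transfer; the basic medium spares the tert-butyl ester and the benzyl ether.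

Step 6
Reactants: 10 tert-butyl 5-(benzyloxy)-3-formyl-2,4-dihydroxy-6-methylbenzoate
Product: 11 tert-butyl 3-formyl-2,4,5-trihydroxy-6-methylbenzoate
Conditions: H2 (1 atm), Pd/C (10% Pd on carbon), EtOAc, rt, stopped after one equivalent of H2; product kept under argon
Reagents that add atoms: none
Why: Hydrogenolysis of the benzyl aryl ether over Pd/C, which should outpace reduction of the aldehyde because the formyl group is deactivated by hydrogen bonds from O2'–H and O4'–H.

Step 7
Reactants: 12 methyl orsellinate
Product: 13 methyl everninate (methyl 2-hydroxy-4-methoxy-6-methylbenzoate)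
Conditions: MeI (1.1 equiv), K2CO3, acetone, reflux
Reagents that add atoms: iodomethane, CI
Why: Williamson O-methylation, selective because the 4-OH para to the ester is the more acidic and the only unchelated phenol, whereas the 2-OH is locked in a hydrogen bond to the ester carbonyl.

Step 8
Reactants: 13 methyl everninate
Product: 14 methyl 3-formyl-2-hydroxy-4-methoxy-6-methylbenzoate
Conditions: MgCl2, Et3N, (CH2O)n, MeCN, reflux; then dilute HCl
Reagents that add atoms: paraformaldehyde (formaldehyde), C=O
Why: Magnesium-mediated ortho-formylation (Casnati–Skattebøl); with O4 methylated, C3 is the only free position ortho to the magnesium phenoxide, so the formyl group can enter nowhere else.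

Step 9
Reactants: 14 methyl 3-formyl-2-hydroxy-4-methoxy-6-methylbenzoate
Product: 15 3-formyl-2-hydroxy-4-methoxy-6-methylbenzoic acid
Conditions: KOH, DMSO–H2O, 80 °C, argon; then cold 2 M HCl
Reagents that add atoms: potassium hydroxide, [K+].[OH-]
Why: Saponification (BAc2) of the hindered methyl ester in aqueous DMSO, where poorly solvated hydroxide is reactive enough; the ortho phenoxide formed first deactivates the non-enolisable aldehyde toward hydroxide, and cold acidification avoids decarboxylation.

Step 10
Reactants: 11 tert-butyl 3-formyl-2,4,5-trihydroxy-6-methylbenzoate; 15 3-formyl-2-hydroxy-4-methoxy-6-methylbenzoic acid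
Product: 16 tert-butyl 3-formyl-5-[(3-formyl-2-hydroxy-4-methoxy-6-methylbenzoyl)oxy]-2,4-dihydroxy-6-methylbenzoate
Conditions: DCC, toluene–Et2O, 0 °C to rt, argon
Reagents that add atoms: none
Why: Carbodiimide-mediated esterification (depside coupling); in 11 the O2'–H and O4'–H groups are tied in hydrogen bonds to the ester and formyl carbonyls and conjugated with them, so the unchelated O5'–H is the nucleophilic phenol, the chelated 2-OH of acid 15 should not compete, and base-free conditions are chosen to avoid acyl migration from O5' to O4'.

Step 11
Reactants: 16 tert-butyl 3-formyl-5-[(3-formyl-2-hydroxy-4-methoxy-6-methylbenzoyl)oxy]-2,4-dihydroxy-6-methylbenzoate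
Product: 17 target
Conditions: CF3CO2H–CH2Cl2 (1:3), 0 °C to rt
Reagents that add atoms: none
Why: Acidolysis of the tert-butyl ester (AAL1, loss of the tert-butyl cation as isobutene) at or below room temperature, conditions under which the hindered diaryl ester, both aldehydes and the methyl ether should persist and the acid should not decarboxylate.

Compound list
1 | acetylacetone (pentane-2,4-dione) | CC(=O)CC(C)=O | starting material
2 | 3-diazopentane-2,4-dione | CC(=O)C(=[N+]=[N-])C(C)=O | intermediate
3 | benzyl alcohol | OCc1ccccc1 | starting material
4 | 3-(benzyloxy)pentane-2,4-dione (keto/enol mixture, drawn as the diketone) | CC(=O)C(OCc1ccccc1)C(C)=O | intermediate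
5 | mono-tert-butyl malonate (3-tert-butoxy-3-oxopropanoic acid) | CC(C)(C)OC(=O)CC(=O)O | starting material
6 | (E)-3-(benzyloxy)-4-oxopent-2-en-2-yl tert-butyl propanedioate (enol malonate, acyloxy group cis to acetyl; formed in situ) | CC(=O)/C(OCc1ccccc1)=C(/C)OC(=O)CC(=O)OC(C)(C)C | intermediate
7 | tert-butyl 5-(benzyloxy)-4,6-dimethyl-2-oxo-2H-pyran-3-carboxylate | CC(C)(C)OC(=O)C1=C(C)C(OCc2ccccc2)=C(C)OC1=O | intermediate
8 | tert-butyl methyl (E)-2-[3-(benzyloxy)-4-oxopentan-2-ylidene]propanedioate (racemic; formed in situ as its sodium enolate) | COC(=O)/C(C(=O)OC(C)(C)C)=C(/C)C(OCc1ccccc1)C(C)=O | intermediate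
9 | tert-butyl 5-(benzyloxy)-2,4-dihydroxy-6-methylbenzoate | CC(C)(C)OC(=O)c1c(C)c(OCc2ccccc2)c(O)cc1O | intermediate
10 | tert-butyl 5-(benzyloxy)-3-formyl-2,4-dihydroxy-6-methylbenzoate | CC(C)(C)OC(=O)c1c(C)c(OCc2ccccc2)c(O)c(C=O)c1O | intermediate
11 | tert-butyl 3-formyl-2,4,5-trihydroxy-6-methylbenzoate | CC(C)(C)OC(=O)c1c(C)c(O)c(O)c(C=O)c1O | intermediate
12 | methyl orsellinate (methyl 2,4-dihydroxy-6-methylbenzoate) | COC(=O)c1c(C)cc(O)cc1O | starting material
13 | methyl everninate (methyl 2-hydroxy-4-methoxy-6-methylbenzoate) | COC(=O)c1c(C)cc(OC)cc1O | intermediate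
14 | methyl 3-formyl-2-hydroxy-4-methoxy-6-methylbenzoate | COC(=O)c1c(C)cc(OC)c(C=O)c1O | intermediate
15 | 3-formyl-2-hydroxy-4-methoxy-6-methylbenzoic acid | OC(=O)c1c(C)cc(OC)c(C=O)c1O | intermediate
16 | tert-butyl 3-formyl-5-[(3-formyl-2-hydroxy-4-methoxy-6-methylbenzoyl)oxy]-2,4-dihydroxy-6-methylbenzoate | COc1cc(C)c(C(=O)Oc2c(C)c(C(=O)OC(C)(C)C)c(O)c(C=O)c2O)c(O)c1C=O | intermediate
17 | 3-formyl-5-[(3-formyl-2-hydroxy-4-methoxy-6-methylbenzoyl)oxy]-2,4-dihydroxy-6-methylbenzoic acid | COc1cc(C)c(C(=O)Oc2c(C)c(C(=O)O)c(O)c(C=O)c2O)c(O)c1C=O | target

Total step count: 11.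
Longest linear sequence: 8 steps (steps 1–6, 10 and 11, from acetylacetone 1 to 17). The ring A branch (steps 7–9) joins at step 10.

Steps most likely to fail

Step 4. Cleavage of the acetyl group by methoxide (retro-Claisen), or stalling at the open-chain dienolate, may outpace carbon acylation, so that ring B does not close. The fallback closes ring B by the aldol mode at C1'–C6' of a linear triketo ester, the established polyketide-type route to orsellinate rings. It sets out from benzyl alcohol 3 and comes back at 9. Benzyl alcohol 3 is alkylated with ethyl bromoacetate (NaH, THF) to ethyl 2-(benzyloxy)acetate F1. The dianion of tert-butyl acetoacetate (NaH, then n-BuLi, THF, 0 °C) is acylated at its terminal carbon by F1 to give tert-butyl 6-(benzyloxy)-3,5-dioxohexanoate F2. The trianion of F2 (LiN(iPr)2, THF, −78 °C) is acetylated at C6 with N-methoxy-N-methylacetamide to give racemic tert-butyl 6-(benzyloxy)-3,5,7-trioxooctanoate F3. Mild base (KHCO3, aqueous MeOH, rt) should then close F3 by attack of C2 on the C7 ketone, and dehydration and enolisation give 9.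

Step 3. The activated half-ester may be consumed by self-condensation, or acylation may take place at carbon, before the enol oxygen is acylated; the enol ester may also be cleaved by base before the Knoevenagel closure. The fallback attaches the malonate through carbon first. It sets out from 4 and comes back at 7. Diketone 4 is converted with (COCl)2 and catalytic DMF (CH2Cl2, 0 °C) into the vinylogous acid chloride 3-(benzyloxy)-4-chloropent-3-en-2-one F4. The sodium enolate of tert-butyl methyl malonate (NaH, THF) displaces chloride by addition–elimination and, after a mild acid quench, gives the open-chain keto malonate 8. Heating 8 in toluene with catalytic pyridinium p-toluenesulfonate while methanol distils should close the lactone through the enol oxygen to pyrone 7.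

Step 10. Acylation may be shared between O5' and O4', the aroyl group may migrate from O5' to O4' during coupling or work-up, and slow coupling may divert the activated acid to an N-acylurea. The fallback removes the choice by protection. It sets out from 10 and comes back at 17. Compound 10 is alkylated at O4', the more acidic and less chelated phenol, with MOMCl and iPr2NEt (CH2Cl2, 0 °C) to tert-butyl 5-(benzyloxy)-3-formyl-2-hydroxy-4-(methoxymethoxy)-6-methylbenzoate F5. Hydrogenolysis (H2, Pd/C, EtOAc) gives tert-butyl 3-formyl-2,5-dihydroxy-4-(methoxymethoxy)-6-methylbenzoate F6, in which O5'–H is the only unchelated phenol. F6 is esterified with acid 15 (DCC, catalytic DMAP, CH2Cl2) to tert-butyl 3-formyl-5-[(3-formyl-2-hydroxy-4-methoxy-6-methylbenzoyl)oxy]-2-hydroxy-4-(methoxymethoxy)-6-methylbenzoate F7. Trifluoroacetic acid in CH2Cl2 should then remove the methoxymethyl ether and the tert-butyl ester together to give 17.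

Further compounds
F1 | step 4 | ethyl 2-(benzyloxy)acetate | CCOC(=O)COCc1ccccc1
F2 | step 4 | tert-butyl 6-(benzyloxy)-3,5-dioxohexanoate | CC(C)(C)OC(=O)CC(=O)CC(=O)COCc1ccccc1
F3 | step 4 | tert-butyl 6-(benzyloxy)-3,5,7-trioxooctanoate (racemic) | CC(C)(C)OC(=O)CC(=O)CC(=O)C(OCc1ccccc1)C(C)=O
F4 | step 3 | 3-(benzyloxy)-4-chloropent-3-en-2-one (E/Z mixture) | CC(=O)C(OCc1ccccc1)=C(C)Cl
F5 | step 10 | tert-butyl 5-(benzyloxy)-3-formyl-2-hydroxy-4-(methoxymethoxy)-6-methylbenzoate | CC(C)(C)OC(=O)c1c(C)c(OCc2ccccc2)c(OCOC)c(C=O)c1O
F6 | step 10 | tert-butyl 3-formyl-2,5-dihydroxy-4-(methoxymethoxy)-6-methylbenzoate | CC(C)(C)OC(=O)c1c(C)c(O)c(OCOC)c(C=O)c1O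
F7 | step 10 | tert-butyl 3-formyl-5-[(3-formyl-2-hydroxy-4-methoxy-6-methylbenzoyl)oxy]-2-hydroxy-4-(methoxymethoxy)-6-methylbenzoate | COCOc1c(C=O)c(O)c(C(=O)OC(C)(C)C)c(C)c1OC(=O)c1c(C)cc(OC)c(C=O)c1O
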